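**Retrosynthetic overview**

1. Numbering runs along the chain from C1' (ArOCH2) to C8' (lactone C=O). The plan rests on the 1,3-syn relation between the γ-lactone ring oxygen on C5' and the oxirane oxygen on C3': a six-membered cyclic carbonate spanning these two oxygens lets C5' fix both oxirane carbons, C3' and C2'.
2. Last bonds made: ArO–C1' (Mitsunobu with umbelliferone), lactone O(C5')–C8', and oxirane O–C2' (the C3' alkoxide displaces iodide).
3. Key disconnection: the 4-(1-iodoalkyl)-4-methyl-1,3-dioxan-2-one goes back to the tert-butyl carbonate of the Z-C2'=C3' homoallylic alcohol and IBr (new bonds O–C3' and C2'–I).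
4. The Z alkene and C5' come from a 4-methyl-5,6-dihydropyran-2-one, made by copper-catalysed vinylogous aldol–lactonisation of the citramalate-derived C5'–C8' aldehyde with the C1'–C4' silyl dienolate and opened with LiAlH4. C7' comes from (R)-citramalic acid.
5. Ring order: dioxolane (protection), dihydropyranone (alkene-geometry template), 1,3-dioxan-2-one (key step), oxirane, γ-lactone; the coumarin rings are bought as umbelliferone.

Key step: step 9

Assumption: (S)-tol-BINAP is taken to send the dienolate to the Si face of aldehyde 4 in step 5 (the antipodal ligand would be used if the sense proved opposite); the C1=C2 geometry of ketene acetal 7 is left undefined because it is lost when that carbon becomes the lactone carbonyl.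

**Route**

Step 1
Reactants: 1 (R)-citramalic acid
Product: 2 (2R)-2-methylbutane-1,2,4-triol
Conditions: BH3·SMe2, B(OMe)3, THF, 0 °C → rt; MeOH quench
Reagents that add atoms: none
Why: Borane reduction of carboxylic acids should take both carboxyl groups to CH2OH while the tertiary carbinol C7' from the chiral pool is not touched.

Step 2
Reactants: 2 (2R)-2-methylbutane-1,2,4-triol
Product: 3 2-[(4R)-2,2,4-trimethyl-1,3-dioxolan-4-yl]ethan-1-ol
Conditions: 2,2-dimethoxypropane, TsOH (cat.), acetone, rt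
Reagents that add atoms: 2,2-dimethoxypropane, COC(C)(C)OC
Why: Acetonide formation under equilibrating conditions should favour the five-membered dioxolane on the 1,2-diol over the 1,3-dioxane, which would carry an axial substituent next to the acetal methyls, leaving the C5' alcohol free.

Step 3
Reactants: 3 2-[(4R)-2,2,4-trimethyl-1,3-dioxolan-4-yl]ethan-1-ol
Product: 4 2-[(4R)-2,2,4-trimethyl-1,3-dioxolan-4-yl]acetaldehyde
Conditions: TEMPO (cat.), PhI(OAc)2, CH2Cl2, rt
Reagents that add atoms: none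
Why: The oxoammonium (TEMPO) oxidation stops at the aldehyde under nearly neutral conditions, which should spare the acetonide and avoid β-elimination of the C7' oxygen.

Step 4
Reactants: 5 methyl 3-methylbut-2-enoate
Product: 7 [(1-methoxy-3-methylbuta-1,3-dien-1-yl)oxy]trimethylsilane, via lithium dienolate 6 (not isolated)
Conditions: LiN(iPr)2, THF, −78 °C; then Me3SiCl, −78 °C → rt; distil
Reagents that add atoms: chlorotrimethylsilane, C[Si](C)(C)Cl
Why: Kinetic γ-deprotonation of the β,β-dimethyl enoate followed by O-silylation of the dienolate is the standard preparation of this silyl ketene acetal.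

Step 5
Reactants: 4 2-[(4R)-2,2,4-trimethyl-1,3-dioxolan-4-yl]acetaldehyde; 7 [(1-methoxy-3-methylbuta-1,3-dien-1-yl)oxy]trimethylsilane
Product: 9 (6S)-4-methyl-6-{[(4R)-2,2,4-trimethyl-1,3-dioxolan-4-yl]methyl}-5,6-dihydro-2H-pyran-2-one, via copper aldolate 8 (not isolated)
Conditions: Cu(OTf)2 (10 mol %), (S)-tol-BINAP (11 mol %), Bu4N[Ph3SiF2] (20 mol %), THF, rt
Reagents that add atoms: none
Why: In this catalytic asymmetric vinylogous Mukaiyama aldol–lactonisation, fluoride turns 7 into a chiral monovalent copper dienolate whose γ-carbon adds to the Si face of the aldehyde under ligand control (setting C5' as 6S), and the Z-configured aldolate 8 closes onto its own ester with loss of methoxide as methoxytrimethylsilane.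

Step 6
Reactants: 9 (6S)-4-methyl-6-{[(4R)-2,2,4-trimethyl-1,3-dioxolan-4-yl]methyl}-5,6-dihydro-2H-pyran-2-one
Product: 10 (2Z,5S)-3-methyl-6-[(4R)-2,2,4-trimethyl-1,3-dioxolan-4-yl]hex-2-ene-1,5-diol
Conditions: LiAlH4, Et2O, −20 → 0 °C; then H2O, 15 % aq. NaOH
Reagents that add atoms: none
Why: 1,2-Reduction of the β,β-disubstituted unsaturated lactone by LiAlH4 should open the ring to the diol, and the Z geometry of C2'=C3' is inherited from the ring.

Step 7
Reactants: 10 (2Z,5S)-3-methyl-6-[(4R)-2,2,4-trimethyl-1,3-dioxolan-4-yl]hex-2-ene-1,5-diol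
Product: 11 (2S,4Z)-6-[(tert-butyldiphenylsilyl)oxy]-4-methyl-1-[(4R)-2,2,4-trimethyl-1,3-dioxolan-4-yl]hex-4-en-2-ol
Conditions: t-BuPh2SiCl (1.05 equiv), imidazole, CH2Cl2, 0 °C
Reagents that add atoms: tert-butyl(chloro)diphenylsilane, CC(C)(C)[Si](Cl)(c1ccccc1)c1ccccc1
Why: Silylation with the bulky chlorosilane should take the primary allylic C1' hydroxyl and leave the secondary C5' hydroxyl, and the resulting ether tolerates the later acid and base steps.

Step 8
Reactants: 11 (2S,4Z)-6-[(tert-butyldiphenylsilyl)oxy]-4-methyl-1-[(4R)-2,2,4-trimethyl-1,3-dioxolan-4-yl]hex-4-en-2-ol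
Product: 12 tert-butyl (2S,4Z)-6-[(tert-butyldiphenylsilyl)oxy]-4-methyl-1-[(4R)-2,2,4-trimethyl-1,3-dioxolan-4-yl]hex-4-en-2-yl carbonate
Conditions: Boc2O, DMAP (0.3 equiv), MeCN, rt
Reagents that add atoms: di-tert-butyl dicarbonate, CC(C)(C)OC(=O)OC(=O)OC(C)(C)C
Why: DMAP-catalysed acylation of the secondary C5' alcohol with Boc2O installs the carbonate nucleophile without touching C5'.

Step 9
Reactants: 12 tert-butyl (2S,4Z)-6-[(tert-butyldiphenylsilyl)oxy]-4-methyl-1-[(4R)-2,2,4-trimethyl-1,3-dioxolan-4-yl]hex-4-en-2-yl carbonate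
Product: 14 (4R,6R)-4-{(1R)-2-[(tert-butyldiphenylsilyl)oxy]-1-iodoethyl}-4-methyl-6-{[(4R)-2,2,4-trimethyl-1,3-dioxolan-4-yl]methyl}-1,3-dioxan-2-one, via tert-butoxydioxanylium bromide 13 (not isolated)
Conditions: IBr (1.5 equiv, 1 M in CH2Cl2), PhMe, −85 °C; then aq. Na2S2O3/NaHCO3
Reagents that add atoms: iodine monobromide, IBr
Why: IBr places an iodonium ion on the Z C2'=C3' alkene and the carbonyl oxygen of the C5' tert-butyl carbonate opens it at the tertiary C3' anti to iodine, giving the 2-tert-butoxy-1,3-dioxan-2-ylium bromide 13, which loses its tert-butyl group to bromide; this is the iodocarbonate cyclisation of homoallylic tert-butyl carbonates with IBr. The one ring formed, the 1,3-dioxan-2-one, closes in the 6-exo mode by O–C3' bond formation, 7-endo attack at C2' being disfavoured by ring size and by the poorer cation-stabilising ability of the secondary carbon. C3' is controlled by C5' through a chair-like transition state in which the C6' arm is equatorial and the alkene carbon C2' is also equatorial, anti to the C4'–C5' bond, because in the other chair the Z substituent C1' would be pressed against C5' (allylic 1,3-strain); the C3' methyl therefore goes axial and the two ring oxygens end up 1,3-syn. C2' is fixed by the stereospecific anti addition of oxygen and iodine across the Z alkene. The step needs facial selectivity between the two alkene faces and regioselectivity for C3', and these should be secured by the Z geometry, the equatorial C5' substituent and the tertiary nature of C3', while the low temperature should keep the acetonide and the silyl ether intact.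

Step 10
Reactants: 14 (4R,6R)-4-{(1R)-2-[(tert-butyldiphenylsilyl)oxy]-1-iodoethyl}-4-methyl-6-{[(4R)-2,2,4-trimethyl-1,3-dioxolan-4-yl]methyl}-1,3-dioxan-2-one
Product: 15 (4R,6R)-4-{(1R)-2-[(tert-butyldiphenylsilyl)oxy]-1-iodoethyl}-6-[(2R)-2,3-dihydroxy-2-methylpropyl]-4-methyl-1,3-dioxan-2-one
Conditions: AcOH/THF/H2O (3:1:1), 40 °C
Reagents that add atoms: none
Why: Acid hydrolysis of the acetonide should leave the cyclic carbonate, the secondary iodide and the silyl ether untouched, which is why the oxirane is kept masked as the iodocarbonate through this step.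

Step 11
Reactants: 15 (4R,6R)-4-{(1R)-2-[(tert-butyldiphenylsilyl)oxy]-1-iodoethyl}-6-[(2R)-2,3-dihydroxy-2-methylpropyl]-4-methyl-1,3-dioxan-2-one
Product: 17 (2R)-3-[(4R,6R)-6-{(1R)-2-[(tert-butyldiphenylsilyl)oxy]-1-iodoethyl}-6-methyl-2-oxo-1,3-dioxan-4-yl]-2-hydroxy-2-methylpropanoic acid, via hydroxy aldehyde 16 (not isolated)
Conditions: TEMPO (cat.), NaOCl (cat.), NaClO2, MeCN/aq. NaH2PO4–Na2HPO4 buffer (pH 6.7), 35 °C
Reagents that add atoms: sodium chlorite, [Na+].[O-]Cl=O
Why: The TEMPO/hypochlorite-catalysed, chlorite-driven oxidation takes the primary C8' alcohol through the aldehyde to the acid at near-neutral pH, and the tertiary C7' hydroxyl cannot be oxidised.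

Step 12
Reactants: 17 (2R)-3-[(4R,6R)-6-{(1R)-2-[(tert-butyldiphenylsilyl)oxy]-1-iodoethyl}-6-methyl-2-oxo-1,3-dioxan-4-yl]-2-hydroxy-2-methylpropanoic acid
Product: 19 (2R,4R)-5-[(2R,3S)-3-{[(tert-butyldiphenylsilyl)oxy]methyl}-2-methyloxiran-2-yl]-2,4-dihydroxy-2-methylpentanoic acid, via iodohydrin acid 18 (not isolated)
Conditions: K2CO3 (3 equiv), MeOH, 0 °C → rt; then cold aq. NaH2PO4 to pH 5, EtOAc
Reagents that add atoms: none
Why: Methanolysis of the cyclic carbonate (acyl cleavage, so C5' and C3' keep their C–O bonds) frees the C3' alkoxide, which displaces iodide at C2' with inversion in an intramolecular Williamson (3-exo-tet) closure, so the oxirane keeps the cis arrangement of C4' and C1' from the Z alkene, while the carboxylate is inert.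

Step 13
Reactants: 19 (2R,4R)-5-[(2R,3S)-3-{[(tert-butyldiphenylsilyl)oxy]methyl}-2-methyloxiran-2-yl]-2,4-dihydroxy-2-methylpentanoic acid
Product: 20 (3R,5R)-5-{[(2R,3S)-3-{[(tert-butyldiphenylsilyl)oxy]methyl}-2-methyloxiran-2-yl]methyl}-3-hydroxy-3-methyloxolan-2-one
Conditions: N,N'-diisopropylcarbodiimide, DMAP (cat.), CH2Cl2, 0 °C → rt
Reagents that add atoms: none
Why: Carbodiimide (Steglich-type) lactonisation of the γ-hydroxy acid closes the five-membered ring at the acyl carbon without acid, so the C5'–O bond and the acid-sensitive oxirane are preserved and the tertiary C7' hydroxyl is too hindered to compete.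

Step 14
Reactants: 20 (3R,5R)-5-{[(2R,3S)-3-{[(tert-butyldiphenylsilyl)oxy]methyl}-2-methyloxiran-2-yl]methyl}-3-hydroxy-3-methyloxolan-2-one
Product: 21 (3R,5R)-3-hydroxy-5-{[(2R,3S)-3-(hydroxymethyl)-2-methyloxiran-2-yl]methyl}-3-methyloxolan-2-one
Conditions: Bu4NF, AcOH (1:1), THF, 0 °C → rt
Reagents that add atoms: none
Why: Fluoride cleavage of the silyl ether, buffered with acetic acid, should free the C1' alcohol without Payne rearrangement of the epoxy alcohol or opening of the lactone.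

Step 15
Reactants: 21 (3R,5R)-3-hydroxy-5-{[(2R,3S)-3-(hydroxymethyl)-2-methyloxiran-2-yl]methyl}-3-methyloxolan-2-one; 22 umbelliferone (7-hydroxy-2H-chromen-2-one)
Product: 23 7-{[(2S,3R)-3-{[(2R,4R)-4-hydroxy-4-methyl-5-oxooxolan-2-yl]methyl}-3-methyloxiran-2-yl]methoxy}-2H-chromen-2-one (target)
Conditions: PPh3, diisopropyl azodicarboxylate, THF, 0 °C → rt
Reagents that add atoms: none
Why: In this Mitsunobu etherification the acidic phenol displaces the activated primary C1' oxygen by SN2 at a CH2 group, so no stereocentre is touched and the tertiary C7' hydroxyl does not react.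

**Compound list**

1 | (R)-citramalic acid, (2R)-2-hydroxy-2-methylbutanedioic acid | OC(=O)C[C@@](C)(O)C(=O)O | starting material
2 | (2R)-2-methylbutane-1,2,4-triol | OCC[C@@](C)(O)CO | intermediate
3 | 2-[(4R)-2,2,4-trimethyl-1,3-dioxolan-4-yl]ethan-1-ol | OCC[C@]1(C)COC(C)(C)O1 | intermediate
4 | 2-[(4R)-2,2,4-trimethyl-1,3-dioxolan-4-yl]acetaldehyde | O=CC[C@]1(C)COC(C)(C)O1 | intermediate
5 | methyl 3-methylbut-2-enoate | COC(=O)C=C(C)C | starting material
6 | lithium 1-methoxy-3-methylbuta-1,3-dien-1-olate | COC([O-])=CC(C)=C.[Li+] | intermediate (not isolated)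
7 | [(1-methoxy-3-methylbuta-1,3-dien-1-yl)oxy]trimethylsilane | COC(O[Si](C)(C)C)=CC(C)=C | intermediate
8 | monovalent copper aldolate of methyl (2Z,5S)-5-hydroxy-3-methyl-6-[(4R)-2,2,4-trimethyl-1,3-dioxolan-4-yl]hex-2-enoate (tol-BINAP on copper not drawn) | COC(=O)/C=C(C)\C[C@H](O[Cu])C[C@]1(C)COC(C)(C)O1 | intermediate (not isolated)
9 | (6S)-4-methyl-6-{[(4R)-2,2,4-trimethyl-1,3-dioxolan-4-yl]methyl}-5,6-dihydro-2H-pyran-2-one | CC1=CC(=O)O[C@H](C[C@]2(C)COC(C)(C)O2)C1 | intermediate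
10 | (2Z,5S)-3-methyl-6-[(4R)-2,2,4-trimethyl-1,3-dioxolan-4-yl]hex-2-ene-1,5-diol | OC/C=C(C)\C[C@H](O)C[C@]1(C)COC(C)(C)O1 | intermediate
11 | (2S,4Z)-6-[(tert-butyldiphenylsilyl)oxy]-4-methyl-1-[(4R)-2,2,4-trimethyl-1,3-dioxolan-4-yl]hex-4-en-2-ol | CC(C)(C)[Si](c1ccccc1)(c2ccccc2)OC/C=C(C)\C[C@H](O)C[C@]3(C)COC(C)(C)O3 | intermediate
12 | tert-butyl (2S,4Z)-6-[(tert-butyldiphenylsilyl)oxy]-4-methyl-1-[(4R)-2,2,4-trimethyl-1,3-dioxolan-4-yl]hex-4-en-2-yl carbonate | CC(C)(C)OC(=O)O[C@@H](C/C(C)=C\CO[Si](c1ccccc1)(c2ccccc2)C(C)(C)C)C[C@]3(C)COC(C)(C)O3 | intermediate (key-step precursor)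
13 | (4R,6R)-2-tert-butoxy-4-{(1R)-2-[(tert-butyldiphenylsilyl)oxy]-1-iodoethyl}-4-methyl-6-{[(4R)-2,2,4-trimethyl-1,3-dioxolan-4-yl]methyl}-1,3-dioxan-2-ylium bromide | CC(C)(C)OC1=[O+][C@H](C[C@]2(C)COC(C)(C)O2)C[C@](C)([C@H](I)CO[Si](c3ccccc3)(c4ccccc4)C(C)(C)C)O1.[Br-] | intermediate (not isolated)
14 | (4R,6R)-4-{(1R)-2-[(tert-butyldiphenylsilyl)oxy]-1-iodoethyl}-4-methyl-6-{[(4R)-2,2,4-trimethyl-1,3-dioxolan-4-yl]methyl}-1,3-dioxan-2-one | O=C1O[C@H](C[C@]2(C)COC(C)(C)O2)C[C@](C)([C@H](I)CO[Si](c3ccccc3)(c4ccccc4)C(C)(C)C)O1 | intermediate (key-step product)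
15 | (4R,6R)-4-{(1R)-2-[(tert-butyldiphenylsilyl)oxy]-1-iodoethyl}-6-[(2R)-2,3-dihydroxy-2-methylpropyl]-4-methyl-1,3-dioxan-2-one | O=C1O[C@H](C[C@@](C)(O)CO)C[C@](C)([C@H](I)CO[Si](c2ccccc2)(c3ccccc3)C(C)(C)C)O1 | intermediate
16 | (2R)-3-[(4R,6R)-6-{(1R)-2-[(tert-butyldiphenylsilyl)oxy]-1-iodoethyl}-6-methyl-2-oxo-1,3-dioxan-4-yl]-2-hydroxy-2-methylpropanal | O=C1O[C@H](C[C@@](C)(O)C=O)C[C@](C)([C@H](I)CO[Si](c2ccccc2)(c3ccccc3)C(C)(C)C)O1 | intermediate (not isolated)
17 | (2R)-3-[(4R,6R)-6-{(1R)-2-[(tert-butyldiphenylsilyl)oxy]-1-iodoethyl}-6-methyl-2-oxo-1,3-dioxan-4-yl]-2-hydroxy-2-methylpropanoic acid | O=C1O[C@H](C[C@@](C)(O)C(=O)O)C[C@](C)([C@H](I)CO[Si](c2ccccc2)(c3ccccc3)C(C)(C)C)O1 | intermediate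
18 | (2R,4R,6R,7R)-8-[(tert-butyldiphenylsilyl)oxy]-2,4,6-trihydroxy-7-iodo-2,6-dimethyloctanoic acid (present as its potassium salt) | OC(=O)[C@](C)(O)C[C@@H](O)C[C@@](C)(O)[C@H](I)CO[Si](c1ccccc1)(c2ccccc2)C(C)(C)C | intermediate (not isolated)
19 | (2R,4R)-5-[(2R,3S)-3-{[(tert-butyldiphenylsilyl)oxy]methyl}-2-methyloxiran-2-yl]-2,4-dihydroxy-2-methylpentanoic acid | OC(=O)[C@](C)(O)C[C@@H](O)C[C@@]1(C)O[C@H]1CO[Si](c2ccccc2)(c3ccccc3)C(C)(C)C | intermediate
20 | (3R,5R)-5-{[(2R,3S)-3-{[(tert-butyldiphenylsilyl)oxy]methyl}-2-methyloxiran-2-yl]methyl}-3-hydroxy-3-methyloxolan-2-one | C[C@]1(C[C@H]2C[C@@](C)(O)C(=O)O2)O[C@H]1CO[Si](c3ccccc3)(c4ccccc4)C(C)(C)C | intermediate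
21 | (3R,5R)-3-hydroxy-5-{[(2R,3S)-3-(hydroxymethyl)-2-methyloxiran-2-yl]methyl}-3-methyloxolan-2-one | C[C@]1(C[C@H]2C[C@@](C)(O)C(=O)O2)O[C@H]1CO | intermediate
22 | umbelliferone, 7-hydroxy-2H-chromen-2-one | Oc1ccc2ccc(=O)oc2c1 | starting material
23 | 7-{[(2S,3R)-3-{[(2R,4R)-4-hydroxy-4-methyl-5-oxooxolan-2-yl]methyl}-3-methyloxiran-2-yl]methoxy}-2H-chromen-2-one | C[C@]1(C[C@H]2C[C@@](C)(O)C(=O)O2)O[C@H]1COc1ccc2ccc(=O)oc2c1 | target

**Step count and risks**

Total step count: 15. Longest linear sequence: 14 steps (steps 1–3 and 5–15 from (R)-citramalic acid); step 4 is a one-step side branch.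

The three steps most likely to fail:

Step 9 (key step). The carbonate may attack the wrong alkene face through the competing chair with the methyl equatorial, which would give the pair of oxirane carbons in the wrong sense relative to C5'. The acetonide may also be lost to traces of HBr. The fallback sets out from 11, returns to the route at 21 and sets the oxirane by reagent control after the lactone is in place. Aqueous acetic acid removes the acetonide of 11 to give (2R,4S,6Z)-8-[(tert-butyldiphenylsilyl)oxy]-2,6-dimethyloct-6-ene-1,2,4-triol F1. TEMPO/PhI(OAc)2 in CH2Cl2 oxidises the primary C8' alcohol, the aldehyde is trapped by the C5' hydroxyl as the lactol (3R,5S)-5-[(2Z)-4-[(tert-butyldiphenylsilyl)oxy]-2-methylbut-2-en-1-yl]-3-methyloxolane-2,3-diol F2, and this is oxidised on to the lactone (3R,5S)-5-[(2Z)-4-[(tert-butyldiphenylsilyl)oxy]-2-methylbut-2-en-1-yl]-3-hydroxy-3-methyloxolan-2-one F3. Bu4NF/AcOH then frees the Z allylic alcohol (3R,5S)-3-hydroxy-5-[(2Z)-4-hydroxy-2-methylbut-2-en-1-yl]-3-methyloxolan-2-one F4. Sharpless asymmetric epoxidation (Ti(OiPr)4, L-(+)-diethyl tartrate, t-BuOOH, 4 Å molecular sieves, CH2Cl2, −20 °C), which on Z 3-methyl allylic alcohols of this kind delivers the (2S,3R) oxirane, should then give 21.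

Step 5. Catalyst control at C5' may be weak or mismatched with this β-branched, β-oxygenated aliphatic aldehyde, and the aldolate may form largely with E geometry and then fail to lactonise. The fallback sets out from 4 and returns at 9. Brown methallylation with (−)-Ipc2B(methallyl) (from (−)-Ipc2BOMe and CH2=C(CH3)CH2MgCl; Et2O, −78 °C; NaOH/H2O2 work-up), which adds to the Si face, should give (2S)-4-methyl-1-[(4R)-2,2,4-trimethyl-1,3-dioxolan-4-yl]pent-4-en-2-ol F5. Acryloyl chloride/Et3N/DMAP gives the acrylate (2S)-4-methyl-1-[(4R)-2,2,4-trimethyl-1,3-dioxolan-4-yl]pent-4-en-2-yl prop-2-enoate F6. Ring-closing metathesis with the second-generation Grubbs catalyst RuCl2(=CHPh)(H2IMes)(PCy3) in refluxing CH2Cl2 then closes the dihydropyranone 9, again with the alkene held Z by the ring.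

Step 11. The tertiary 1,2-diol or the α-hydroxy aldehyde may undergo oxidative C7'–C8' cleavage, and the secondary iodide may be attacked by hypochlorite. The fallback sets out from 15 and returns at 20, so that the free acid is never made and steps 12 and 13 are bypassed. K2CO3/MeOH first converts the iodocarbonate of 15 into the oxirane, giving (2R,4R)-5-[(2R,3S)-3-{[(tert-butyldiphenylsilyl)oxy]methyl}-2-methyloxiran-2-yl]-2-methylpentane-1,2,4-triol F7. TEMPO/PhI(OAc)2 (CH2Cl2, solid NaHCO3) then oxidises the primary C8' alcohol, the C5' hydroxyl captures the aldehyde as the lactol (3R,5R)-5-{[(2R,3S)-3-{[(tert-butyldiphenylsilyl)oxy]methyl}-2-methyloxiran-2-yl]methyl}-3-methyloxolane-2,3-diol F8, and further oxidation of the lactol gives lactone 20.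

**Further compounds**

F1 | step 9 | (2R,4S,6Z)-8-[(tert-butyldiphenylsilyl)oxy]-2,6-dimethyloct-6-ene-1,2,4-triol | CC(C)(C)[Si](c1ccccc1)(c2ccccc2)OC/C=C(C)\C[C@H](O)C[C@@](C)(O)CO
F2 | step 9 | (3R,5S)-5-[(2Z)-4-[(tert-butyldiphenylsilyl)oxy]-2-methylbut-2-en-1-yl]-3-methyloxolane-2,3-diol (lactol, mixture of anomers) | C/C(C[C@H]1C[C@@](C)(O)C(O)O1)=C/CO[Si](c2ccccc2)(c3ccccc3)C(C)(C)C
F3 | step 9 | (3R,5S)-5-[(2Z)-4-[(tert-butyldiphenylsilyl)oxy]-2-methylbut-2-en-1-yl]-3-hydroxy-3-methyloxolan-2-one | C/C(C[C@H]1C[C@@](C)(O)C(=O)O1)=C/CO[Si](c2ccccc2)(c3ccccc3)C(C)(C)C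
F4 | step 9 | (3R,5S)-3-hydroxy-5-[(2Z)-4-hydroxy-2-methylbut-2-en-1-yl]-3-methyloxolan-2-one | C/C(C[C@H]1C[C@@](C)(O)C(=O)O1)=C/CO
F5 | step 5 | (2S)-4-methyl-1-[(4R)-2,2,4-trimethyl-1,3-dioxolan-4-yl]pent-4-en-2-ol | CC(=C)C[C@H](O)C[C@]1(C)COC(C)(C)O1
F6 | step 5 | (2S)-4-methyl-1-[(4R)-2,2,4-trimethyl-1,3-dioxolan-4-yl]pent-4-en-2-yl prop-2-enoate | C=CC(=O)O[C@@H](CC(C)=C)C[C@]1(C)COC(C)(C)O1
F7 | step 11 | (2R,4R)-5-[(2R,3S)-3-{[(tert-butyldiphenylsilyl)oxy]methyl}-2-methyloxiran-2-yl]-2-methylpentane-1,2,4-triol | OC[C@](C)(O)C[C@@H](O)C[C@@]1(C)O[C@H]1CO[Si](c2ccccc2)(c3ccccc3)C(C)(C)C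
F8 | step 11 | (3R,5R)-5-{[(2R,3S)-3-{[(tert-butyldiphenylsilyl)oxy]methyl}-2-methyloxiran-2-yl]methyl}-3-methyloxolane-2,3-diol (lactol, mixture of anomers) | C[C@]1(C[C@H]2C[C@@](C)(O)C(O)O2)O[C@H]1CO[Si](c3ccccc3)(c4ccccc4)C(C)(C)C
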